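**Plan**

- Retrosynthesis: the O7–S bond of the sulfate and the two benzyl ethers are cut first. Ring C is then opened at C3–C4, giving a 2-(1-arylvinyloxy)benzoate. The C2=C3 enol ether goes back to an aryl ester carbonyl (methylenation), and the O1–C2 bond to an O-aroylation of a 2,4,6-trioxygenated benzoate.
- Forward: ring A is bought with C4 already attached as the carboxyl group, ring B arrives with the aroyl chloride, and ring C is the only ring made, closed by C-acylation of the vinyl ether.
- Enabling feature: O1–C2=C3 is an enol ether. Its nucleophilic terminal carbon C3 and the carboxyl carbon C4 (on C4a) are the ends of the six-atom chain C4–C4a–C8a–O1–C2–C3. O7 is the only ring-A oxygen para to that carboxyl, so it can be marked from the start.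
- Stereochemistry: the target has no stereocentre and no configurable double bond, so nothing has to be controlled.

Key step: step 7

Remark: the target is drawn as the free hydrogen sulfate. Aryl hydrogen sulfates hydrolyse under their own acidity, so the sulfate is carried as its sodium salt and protonated only in the last operation.

Remark: a free 2-(1-arylvinyloxy)benzoic acid is expected to protonate its own enol ether and add the carboxyl group across it. The carboxyl group is therefore unveiled as a salt (9) and activated without any proton source.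

**Route**

Step 1
Reactants: 1 2,4,6-trihydroxybenzoic acid (dried in vacuo at rt); 2 2-(trimethylsilyl)ethanol
Product: 3 2-(trimethylsilyl)ethyl 2,4,6-trihydroxybenzoate
Conditions: PPh3, DIAD, THF, 0 °C to rt
Reagents that add atoms: none
Why: Mitsunobu esterification, in which the carboxylic acid (by far the most acidic site) protonates the betaine and its carboxylate displaces the activated primary alcohol at a temperature below that of decarboxylation, while the phenols should stay untouched.

Step 2
Reactants: 3 2-(trimethylsilyl)ethyl 2,4,6-trihydroxybenzoate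
Product: 4 2-(trimethylsilyl)ethyl 2,6-dihydroxy-4-(methoxymethoxy)benzoate
Conditions: MOMCl (1.05 equiv), iPr2NEt, THF/CH2Cl2, 0 °C
Reagents that add atoms: chloromethyl methyl ether, COCCl
Why: Williamson-type O-alkylation (MOM ether formation), selective because the 4-hydroxyl para to the ester is the most acidic and the only one not hydrogen-bonded to the ester group.

Step 3
Reactants: 4 2-(trimethylsilyl)ethyl 2,6-dihydroxy-4-(methoxymethoxy)benzoate
Product: 5 2-(trimethylsilyl)ethyl 2-(benzyloxy)-6-hydroxy-4-(methoxymethoxy)benzoate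
Conditions: BnBr (1.05 equiv), K2CO3, acetone, rt to 40 °C
Reagents that add atoms: benzyl bromide, BrCc1ccccc1
Why: Williamson ether synthesis on one of two equivalent ortho hydroxyls; after the first benzylation the remaining hydroxyl is locked in a hydrogen bond to the ester carbonyl, which should hold the reaction at the monoether.

Step 4
Reactants: 5 2-(trimethylsilyl)ethyl 2-(benzyloxy)-6-hydroxy-4-(methoxymethoxy)benzoate; 6 4-(benzyloxy)benzoyl chloride
Product: 7 2-(trimethylsilyl)ethyl 2-(benzyloxy)-6-{[4-(benzyloxy)benzoyl]oxy}-4-(methoxymethoxy)benzoate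
Conditions: Et3N, DMAP (cat.), CH2Cl2, 0 °C to rt
Reagents that add atoms: none
Why: DMAP-catalysed O-acylation of a phenol by an aroyl chloride, the acylpyridinium intermediate being reactive enough to acylate the chelated hydroxyl.

Step 5
Reactants: 7 2-(trimethylsilyl)ethyl 2-(benzyloxy)-6-{[4-(benzyloxy)benzoyl]oxy}-4-(methoxymethoxy)benzoate
Product: 8 2-(trimethylsilyl)ethyl 2-(benzyloxy)-6-({1-[4-(benzyloxy)phenyl]ethenyl}oxy)-4-(methoxymethoxy)benzoate
Conditions: Cp2Ti(μ-Cl)(μ-CH2)AlMe2 (Tebbe reagent, 1.2 equiv), pyridine (cat.), THF/toluene, −40 to 0 °C; aq NaOH quench; basic Al2O3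
Reagents that add atoms: Tebbe reagent, C[Al-]1(C)C[Ti](C2C=CC=C2)(C2C=CC=C2)[Cl+]1
Why: Tebbe methylenation of an ester carbonyl, a standard way from aryl benzoates to aryl 1-arylvinyl ethers; the bulky titanocene methylidene should add to the open aryl 4-benzyloxybenzoate carbonyl and leave the di-ortho-substituted silylethyl benzoate alone.

Step 6
Reactants: 8 2-(trimethylsilyl)ethyl 2-(benzyloxy)-6-({1-[4-(benzyloxy)phenyl]ethenyl}oxy)-4-(methoxymethoxy)benzoate
Product: 9 tris(dimethylamino)sulfonium 2-(benzyloxy)-6-({1-[4-(benzyloxy)phenyl]ethenyl}oxy)-4-(methoxymethoxy)benzoate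
Conditions: (Me2N)3S+ Me3SiF2− (TASF, 0.98 equiv), MeCN/THF, 0 °C to rt; evaporation, toluene azeotrope, no aqueous or acidic work-up
Reagents that add atoms: tris(dimethylamino)sulfonium difluorotrimethylsilicate, CN(C)[S+](N(C)C)N(C)C.C[Si-](C)(C)(F)F
Why: fluoride-induced β-elimination of a 2-(trimethylsilyl)ethyl ester, in which anhydrous fluoride attacks silicon and ethene is expelled, so the hindered carboxylate is released as a salt under aprotic conditions that an enol ether tolerates, with only gaseous by-products.

Step 7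
Reactants: 9 tris(dimethylamino)sulfonium 2-(benzyloxy)-6-({1-[4-(benzyloxy)phenyl]ethenyl}oxy)-4-(methoxymethoxy)benzoate
Product: 11 5-(benzyloxy)-2-[4-(benzyloxy)phenyl]-7-(methoxymethoxy)-4H-chromen-4-one, via aroyl triflate 10 (not isolated)
Conditions: 9 added over 1 h to Tf2O (1.0 equiv), 2,6-di-tert-butyl-4-methylpyridine (2.5 equiv), CH2Cl2 (final 0.01 M), −78 °C, then to 0 °C; aq NaHCO3
Reagents that add atoms: trifluoromethanesulfonic anhydride, O=S(=O)(OS(=O)(=O)C(F)(F)F)C(F)(F)F (its CF3SO2 group stands in 10 and is lost again on the way to 11)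
Why: Proposed new method: triflic anhydride turns the carboxylate into the aroyl triflate 10, which the oxygen donors at C5, C7 and C8a let ionise to an acylium ion; the CH2 terminus of the vinyl ether (C3) attacks C4, the C2 oxocarbenium ion so formed is stabilised by O1 and the 4-benzyloxyphenyl ring, and the hindered pyridine removes the C3 proton to give the aromatic pyranone. The closest known reaction types are the β-acylation of vinyl ethers by reactive acid chlorides and anhydrides, the acylation of alkenes and arenes by mixed carboxylic triflic anhydrides, and the Friedel-Crafts closure of 3-aryloxyacrylic acids to chromones. Ring C closes in a six-membered mode that is endo with respect to the vinyl ether double bond (6-endo-trig) and exo with respect to the acyl group. No stereocentre is formed. The step needs C-acylation at C3 in preference to protonation of the enol ether (which would let the neighbouring carboxyl add and give a 2-aryl-2-methyl-1,3-benzodioxin-4-one) and to intermolecular acylation; proton-free activation of a salt, the buffered medium, high dilution and the six-atom spacing between C3 and C4 should secure this.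

Step 8
Reactants: 11 5-(benzyloxy)-2-[4-(benzyloxy)phenyl]-7-(methoxymethoxy)-4H-chromen-4-one
Product: 12 5-(benzyloxy)-2-[4-(benzyloxy)phenyl]-7-hydroxy-4H-chromen-4-one
Conditions: HCl (1.25 M in MeOH), THF, 40 °C
Reagents that add atoms: none
Why: acid-catalysed cleavage of the MOM acetal by transacetalisation to methanol, which the aromatic pyranone tolerates and which should leave the benzyl ethers in place under these mild conditions.

Step 9
Reactants: 12 5-(benzyloxy)-2-[4-(benzyloxy)phenyl]-7-hydroxy-4H-chromen-4-one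
Product: 13 sodium 5-(benzyloxy)-2-[4-(benzyloxy)phenyl]-4-oxo-4H-chromen-7-yl sulfate
Conditions: SO3·pyridine (3 equiv), pyridine, 40 °C; then aq NaHCO3; Sephadex LH-20
Reagents that add atoms: sulfur trioxide–pyridine complex, O=S(=O)([O-])[n+]1ccccc1; sodium hydrogencarbonate, [Na+].OC([O-])=O
Why: O-sulfation of a phenol with the sulfur trioxide–pyridine complex, unambiguous in position because the 7-hydroxyl is the only free hydroxyl, followed by exchange of pyridinium for sodium so that no pyridine is carried into the hydrogenolysis.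

Step 10
Reactants: 13 sodium 5-(benzyloxy)-2-[4-(benzyloxy)phenyl]-4-oxo-4H-chromen-7-yl sulfate
Product: 15 apigenin 7-sulfate (5-hydroxy-2-(4-hydroxyphenyl)-4-oxo-4H-chromen-7-yl hydrogen sulfate), via sodium apigenin 7-sulfate 14 (not isolated)
Conditions: H2 (1 atm), Pd/C (10% Pd on carbon), MeOH/THF/H2O, rt; filtration; then HCl (0.1 M aq, 1.0 equiv), 0 °C, C18 desalting, freeze-drying
Reagents that add atoms: none
Why: catalytic hydrogenolysis of the two aryl benzyl ethers over Pd/C, under which an aryl sulfate salt and the C2=C3 bond of the aromatic pyranone should persist at atmospheric pressure, followed by protonation of the sulfate with one equivalent of cold mineral acid.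

**Compound list**

1 | 2,4,6-trihydroxybenzoic acid | OC(=O)c1c(O)cc(O)cc1O | starting material
2 | 2-(trimethylsilyl)ethanol | C[Si](C)(C)CCO | starting material
3 | 2-(trimethylsilyl)ethyl 2,4,6-trihydroxybenzoate | C[Si](C)(C)CCOC(=O)c1c(O)cc(O)cc1O | intermediate
4 | 2-(trimethylsilyl)ethyl 2,6-dihydroxy-4-(methoxymethoxy)benzoate | C[Si](C)(C)CCOC(=O)c1c(O)cc(OCOC)cc1O | intermediate
5 | 2-(trimethylsilyl)ethyl 2-(benzyloxy)-6-hydroxy-4-(methoxymethoxy)benzoate | C[Si](C)(C)CCOC(=O)c1c(O)cc(OCOC)cc1OCc1ccccc1 | intermediate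
6 | 4-(benzyloxy)benzoyl chloride | O=C(Cl)c1ccc(OCc2ccccc2)cc1 | starting material
7 | 2-(trimethylsilyl)ethyl 2-(benzyloxy)-6-{[4-(benzyloxy)benzoyl]oxy}-4-(methoxymethoxy)benzoate | C[Si](C)(C)CCOC(=O)c1c(OCc2ccccc2)cc(OCOC)cc1OC(=O)c1ccc(OCc2ccccc2)cc1 | intermediate
8 | 2-(trimethylsilyl)ethyl 2-(benzyloxy)-6-({1-[4-(benzyloxy)phenyl]ethenyl}oxy)-4-(methoxymethoxy)benzoate | C[Si](C)(C)CCOC(=O)c1c(OCc2ccccc2)cc(OCOC)cc1OC(=C)c1ccc(OCc2ccccc2)cc1 | intermediate
9 | tris(dimethylamino)sulfonium 2-(benzyloxy)-6-({1-[4-(benzyloxy)phenyl]ethenyl}oxy)-4-(methoxymethoxy)benzoate | CN(C)[S+](N(C)C)N(C)C.[O-]C(=O)c1c(OCc2ccccc2)cc(OCOC)cc1OC(=C)c1ccc(OCc2ccccc2)cc1 | intermediate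
10 | 2-(benzyloxy)-6-({1-[4-(benzyloxy)phenyl]ethenyl}oxy)-4-(methoxymethoxy)benzoic trifluoromethanesulfonic anhydride (aroyl triflate) | O=C(OS(=O)(=O)C(F)(F)F)c1c(OCc2ccccc2)cc(OCOC)cc1OC(=C)c1ccc(OCc2ccccc2)cc1 | intermediate
11 | 5-(benzyloxy)-2-[4-(benzyloxy)phenyl]-7-(methoxymethoxy)-4H-chromen-4-one | O=c1cc(-c2ccc(OCc3ccccc3)cc2)oc2cc(OCOC)cc(OCc3ccccc3)c12 | intermediate
12 | 5-(benzyloxy)-2-[4-(benzyloxy)phenyl]-7-hydroxy-4H-chromen-4-one | O=c1cc(-c2ccc(OCc3ccccc3)cc2)oc2cc(O)cc(OCc3ccccc3)c12 | intermediate
13 | sodium 5-(benzyloxy)-2-[4-(benzyloxy)phenyl]-4-oxo-4H-chromen-7-yl sulfate | O=c1cc(-c2ccc(OCc3ccccc3)cc2)oc2cc(OS(=O)(=O)[O-])cc(OCc3ccccc3)c12.[Na+] | intermediate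
14 | sodium apigenin 7-sulfate (sodium 5-hydroxy-2-(4-hydroxyphenyl)-4-oxo-4H-chromen-7-yl sulfate) | O=c1cc(-c2ccc(O)cc2)oc2cc(OS(=O)(=O)[O-])cc(O)c12.[Na+] | intermediate
15 | apigenin 7-sulfate (5-hydroxy-2-(4-hydroxyphenyl)-4-oxo-4H-chromen-7-yl hydrogen sulfate) | O=c1cc(-c2ccc(O)cc2)oc2cc(OS(=O)(=O)O)cc(O)c12 | target

**Count**

Total steps: 10. Longest linear sequence: 10 steps (from 1; compounds 2 and 6 are bought).

**Steps most likely to fail**

Step 7 (proposed method). The enol ether may be attacked by the anhydride or by adventitious acid before the acylium ion reaches C3, acylation may run between molecules and give oligomers, or the MOM acetal may be lost in the electrophilic medium. The fallback uses known enolate C-acylation and cyclodehydration (Baker-Venkataraman type), which builds ring C through C2–C3 and O1–C2 instead of C3–C4. It sets out from acid chloride 6 and comes back to the route at 12. Commercial 1-(2,4,6-trihydroxyphenyl)ethanone is MOM-protected at the para hydroxyl (MOMCl, iPr2NEt) to give 1-[2,6-dihydroxy-4-(methoxymethoxy)phenyl]ethanone F1. Monobenzylation (BnBr, K2CO3) gives 1-[2-(benzyloxy)-6-hydroxy-4-(methoxymethoxy)phenyl]ethanone F2. Its dianion (LiN(SiMe3)2, 3 equiv, THF, −78 °C) is C-acylated by 6 to give 1-[2-(benzyloxy)-6-hydroxy-4-(methoxymethoxy)phenyl]-3-[4-(benzyloxy)phenyl]propane-1,3-dione F3. HCl in MeOH/THF at 50 °C should then effect cyclodehydration and MOM removal in one operation, giving 12.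

Step 5. The titanium reagent may also methylenate the hindered silylethyl ester, or the electron-rich enol ether may hydrolyse during quench and chromatography. The fallback forms the O1–C2 bond by C–O coupling instead of making C2=C3 by olefination. It sets out from phenol 5 (step 4 is skipped) and comes back at 8. 1-(Benzyloxy)-4-(1-bromoethenyl)benzene F4 is prepared from commercial 1-[4-(benzyloxy)phenyl]ethanone with (PhO)3P, Br2 and Et3N in CH2Cl2. It is then coupled with 5 in an Ullmann-type O-vinylation (CuI 10 mol%, N,N-dimethylglycine, Cs2CO3, 1,4-dioxane, 90 °C).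

Step 2. Discrimination between the para and ortho hydroxyls may be incomplete and a second alkylation may follow; upstream, step 1 carries a risk of decarboxylation. The fallback fixes the regiochemistry by a cyclic acetal instead of relying on acidity differences. It sets out from acid 1, bypasses steps 1 to 3 and comes back at 5. Acid 1 with acetone, (CF3CO)2O and CF3CO2H gives 5,7-dihydroxy-2,2-dimethyl-4H-1,3-benzodioxin-4-one F5. MOMCl and iPr2NEt alkylate the unchelated 7-hydroxyl to give 5-hydroxy-7-(methoxymethoxy)-2,2-dimethyl-4H-1,3-benzodioxin-4-one F6. BnBr and K2CO3 in DMF give 5-(benzyloxy)-7-(methoxymethoxy)-2,2-dimethyl-4H-1,3-benzodioxin-4-one F7. Sodium 2-(trimethylsilyl)ethoxide (from 2 and NaH, THF) opens the dioxinone to ester 5 with the ortho hydroxyl free.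

**Further compounds**

F1 | step 7 | 1-[2,6-dihydroxy-4-(methoxymethoxy)phenyl]ethanone | CC(=O)c1c(O)cc(OCOC)cc1O
F2 | step 7 | 1-[2-(benzyloxy)-6-hydroxy-4-(methoxymethoxy)phenyl]ethanone | CC(=O)c1c(O)cc(OCOC)cc1OCc1ccccc1
F3 | step 7 | 1-[2-(benzyloxy)-6-hydroxy-4-(methoxymethoxy)phenyl]-3-[4-(benzyloxy)phenyl]propane-1,3-dione | O=C(CC(=O)c1ccc(OCc2ccccc2)cc1)c1c(O)cc(OCOC)cc1OCc1ccccc1
F4 | step 5 | 1-(benzyloxy)-4-(1-bromoethenyl)benzene | C=C(Br)c1ccc(OCc2ccccc2)cc1
F5 | step 2 | 5,7-dihydroxy-2,2-dimethyl-4H-1,3-benzodioxin-4-one | CC1(C)OC(=O)c2c(O)cc(O)cc2O1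
F6 | step 2 | 5-hydroxy-7-(methoxymethoxy)-2,2-dimethyl-4H-1,3-benzodioxin-4-one | CC1(C)OC(=O)c2c(O)cc(OCOC)cc2O1
F7 | step 2 | 5-(benzyloxy)-7-(methoxymethoxy)-2,2-dimethyl-4H-1,3-benzodioxin-4-one | CC1(C)OC(=O)c2c(OCc3ccccc3)cc(OCOC)cc2O1
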